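- No rate constant for J + L is given, so I have to draw one from Saturday's and Tuesday's runs, in which J is fed into a flask holding L.

| setting | Saturday's | Tuesday's | flask |
|---|---|---|---|
| J | 0.13 M (fed, over 6.0 d) | 0.52 M (fed, over 6.0 d) | 0.26 M (fed, over 6.0 d) |
| L | 1.3 equiv | 1.3 equiv | 1.30 equiv |
| remark | run made earlier; the fed solution adds 0.50 times the starting volume | run made earlier; the fed solution adds 0.50 times the starting volume | the fed solution adds 0.50 times the starting volume |
| time |  |  | 6.0 d |

| run | time / d | J / % | E / % |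
|---|---|---|---|
| Saturday's | 0.417 | 4 | 0 |
| Saturday's | 1.25 | 14 | 4 |
| Saturday's | 2.00 | 26 | 5 |
| Saturday's | 3.00 | 42 | 6 |
| Saturday's | 5.00 | 58 | 11 |
| Tuesday's | 0.417 | 6 | 2 |
| Tuesday's | 0.833 | 13 | 3 |
| Tuesday's | 1.25 | 15 | 4 |
| Tuesday's | 2.50 | 25 | 6 |
| Tuesday's | 5.00 | 37 | 12 |

(readings scatter by 2 percentage points)

* J at 6.0 d, in percent of the J charged
* E at 6.0 d, in percent of the J charged
* D at 6.0 d, in percent of the J charged
* G at 6.0 d, in percent of the J charged

- charges are per starting volume, the dose included; the dosed solution carries all of it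
- the numbers in the tables scatter by 2 percentage points (one standard deviation)
- percentages count the whole charge, also what has not yet gone in
- a reading or a percentage of E counts all its forms, free or not

- One thing looks wrong: Tuesday's run has 4.00 times Saturday's charge, yet at 5.00 d it has consumed 46.3% of its J against Saturday's 25.3%, a factor of 1.83.
- J gone is the fed share less the J read, and it grows with [L] times the mean J. On a straight rise, that mean is 0.5 of the J left at the end.
- So I divide the ratio of J gone to J left by the time and by mean [L]. For mean [L], I take the volume at mid-time and a guessed 1.50 L per J gone, between one for a mono adduct and two for G, with 0.5 of that spent on average.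
- Saturday gives 0.443 M⁻¹ d⁻¹ at 3.00 d and 0.732 M⁻¹ d⁻¹ at 5.00 d. Tuesday gives 0.482 M⁻¹ d⁻¹ at 2.50 d and 0.611 M⁻¹ d⁻¹ at 5.00 d.
- Tuesday reads above Saturday early and below it late, so the charge opens no steady gap and the odd factor clears. A reading scatters by 2 percentage points, against Saturday's 8.00% J gone at 3.00 d, so I read no trend into the climb within each run.
- I carry their mean, 0.567 M⁻¹ d⁻¹, the clearance w: gone-to-left ratio per day and per molar of mean [L]. Times [L], it is a pseudo-first-order constant.
- For this flask, unspent L would give a ratio of 0.920. Letting L fall with J gone gives 0.701, so I expect 58.8% J left at 6.0 d.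
- The forecast says J 52%, E 14%, D 19% and G 15%, and calls the rate “sub-linear in concentration, partly from L depletion”.
- The flask gives J 59.5%, E 13.4%, D 5.41% and G 5.94%.

    J + L → E (k = 6.20 × 10⁻⁴ M⁻¹ min⁻¹)
    J + L → D (k = 1.30 × 10⁻⁴ M⁻¹ min⁻¹)
    L + E → G (k = 4.10 × 10⁻⁴ M⁻¹ min⁻¹)
    L + D → G (k = 4.30 × 10⁻⁴ M⁻¹ min⁻¹)
    L + E → Z (k = 0.00150 M⁻¹ min⁻¹)
    Q ⇌ E, rate k6*(cs6 - [E]) while solid is left; crystals form when [E] > cs6 (solubility = 0.0900 M, k = 0.0300 min⁻¹)

- My J stands 0.70 points below the flask's. The neighbour holds the equivalents and takes 0.65 M of J. The same w gives an unspent ratio of 2.30, then 1.50, so 40.0% J left. The neighbour holds 44.6% J at 6.00 d, 4.6 points above that reckoning.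

All runs were computed for substances that don't exist; noise was put on by code.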